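## Structural features

The target 35 is a C15 acetogenin, numbered C1–C15 from the alkyne terminus. An ether oxygen bridges C6 and C12, so the core is an oxocane (ring atoms O, C6–C12). It carries a (Z)-pent-2-en-4-ynyl chain at C6 and a 1-acetoxypropyl chain at C12, cis to each other across the ring oxygen.

The six stereocentres (6R,7R,9R,10S,12R,13S) form three adjacent oxygenated pairs separated by the methylenes C8 and C11. C6/C7 (ether carbon and acetoxy carbon) is syn, with both substituents cis on the ring. C9/C10 (free diol) is anti in the chain, which is cis on the ring. C12/C13 (ether carbon and exocyclic acetoxy carbon) is anti.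

The fragile parts are the Z-enyne with its terminal alkyne (no hydrogenation, little tolerance of strong base), the two secondary acetates beside a free diol (acyl migration), and the β-alkoxy aldehydes met on the way (elimination). The real difficulty is closing an eight-membered ring while fixing C6 relative to C12 (cis-2,8) and setting the C6/C7 pair.

The key step uses the O12–C6–C7–O unit inside the oxocane. A (Z)-enol ether on O12 that carries an allylic boron adds through its γ-carbon C6 to a C7 aldehyde, which forms the ring bond C6–C7 and both stereocentres at once. The cis-9,10-diol is held as an acetonide to fold the chain. Precursor 25 and product 26 were checked centre by centre against 35 and agree at every shared carbon, so no structure needed correction.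

## Logic of the disconnections

35 ⇐ 34 ⇐ 33 ⇐ 32. The cuts are the two acetal C–O bonds at O9/O10, the two O–acyl bonds at O7 and O13, and the silyl bonds at O7, O13 and C1. Acetates beside a free diol can migrate, so the diol stays masked until both acetates are in place and the acetonide is removed last. All three silyl groups fall in one operation. The forward demand is an acetal hydrolysis mild enough for two acetates and the enyne.

32 ⇐ 30 + 31. The cut is C3=C4. The Z-enyne is the most fragile unit, so it enters late and in one step that brings C1–C3 with the Z geometry. This leaves 30 without any unsaturation. The forward step must add to a β-alkoxy aldehyde faster than it enolises it, and must be Z-selective.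

30 ⇐ 29 ⇐ 27 ⇐ 26. The cuts are the C4 oxidation level, the C4–O bond and the O7–Si bond. The vinyl group left on C6 by the key step is exactly C4–C5, so anti-Markovnikov hydration and oxidation give the aldehyde with no new C–C bond. The C7 hydroxyl must be silylated first.

26 ⇐ 25. The cut is C6–C7. It opens the oxocane and removes two stereocentres, leaving an acyclic chain whose four remaining centres are set earlier. The forward step needs a (Z)-enol ether, a closed chair transition state, and face selection at C6 by the C12 centre.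

25 ⇐ 24 ⇐ 21 + 22. The cuts are the C7 carbonyl (back to the carbinol) and the C4–B bond. An aldehyde cannot sit beside the allylboronate, nor beside the organolithium that makes it. The C7 oxygen is therefore carried as a free hydroxyl (a lithium alkoxide during metalation), and the aldehyde is unveiled by a neutral oxidation with no acid or fluoride step in the presence of the enol ether and the C–B bond. The forward demand is a double deprotonation and chelation-controlled Z geometry.

21 ⇐ 20 ⇐ 18 + 19 ⇐ 17 ⇐ 16 ⇐ 14. The cuts are the O12–C6 ether bond, the temporary ester and benzyl groups, and the C7–O bond. The allyl group must follow the hydroboration of C7=C8, because two terminal olefins could not be told apart. O12 therefore stays benzylated until then, and the C7 hydroxyl is briefly an acetate. The allylation must not pass through an O12 alkoxide next to the O13 silyl ether (1,2-silyl shift), so an acid-catalysed imidate alkylation is used.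

14 ⇐ 13 ⇐ 10 + 11. The cut is C9–C10. It creates both C9 and C10 and brings in C7–C9 as one three-carbon unit. The forward step must be anti-selective and must attack the Re face of C10. The nearest stereocentre is β (C12) and the needed 1,3-relationship is syn, so the reagent must control the face.

10 ⇐ 8 ⇐ 7 ⇐ 5 + 6 ⇐ 4 ⇐ 2 ⇐ 1. The cuts are C14–C15, the one-carbon olefin mask on C10, and the O–benzyl and O–silyl bonds. C12 and C13 come unchanged from the chiral pool. The epoxide ties O13 to C14, so O12 is the only free hydroxyl when the benzyl group goes on, and O12 and O13 are differentiated without a selective protection. The forward demands are epoxide closure with retention at C13, alkylation faster than Payne rearrangement, and methyl attack at C14 only.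

## Other disconnections considered

Alternative 1: The cut is C11–C12, with C12 as an oxocarbenium carbon. In the forward step SnCl4 would ionise the α-acetoxy ether A2, and the terminal olefin would attack 8-endo to give oxocene A1 after loss of a C9 proton.
- In its favour: A2 is assembled convergently from two small pieces, and the ring and the cis-2,8 relationship should arise in one step.
- Against it here: A1 lacks both C9/C10 oxygens, so a face-selective syn-dihydroxylation of a ring olefin must follow. The monosubstituted olefin is a weak nucleophile that passes through a secondary cation, and proton loss could occur toward C9 or C11. The C13 benzyloxy group next to the cationic carbon slows ionisation and is awkward to remove beside an enyne.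
- Comparison: on convergence and on avoiding organometallic intermediates this alternative is the better plan. On structure the chosen plan is better, because 26 already holds all six stereocentres. On step economy the two are about equal once the diol installation is counted.

Alternative 2: The cut is C7–C8 together with C10–O. In the forward step the ketene acetal A4, generated in situ, would undergo a [3,3] shift to the eight-membered lactone A3 with a Z ring olefin.
- In its favour: a concerted ring expansion is the most dependable of the four ring-forming events, which makes this alternative the better one on that point. C12 and C13 can come from the chiral pool, as in the chosen plan (equal).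
- Against it here: A3 holds only two of the six stereocentres. C6 is a carbonyl that must become a carbinol-ether carbon bearing C5 cis to the C12 chain. C7 must be hydroxylated and C9=C10 dihydroxylated, all under substrate control on a flexible ring.
- Comparison: the mechanism is safer, but the structure delivered is much less advanced, and the route after the ring closure would be clearly longer than the seven steps that follow 26.

Alternative 3: The cut is C8–C9. In the forward step SmI2 (samarium diiodide, divalent samarium) would turn the bromomethyl ketone A6 into a samarium enolate that adds to the C9 aldehyde, closing oxocanone A5.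
- In its favour: the conditions are mild and tolerate silyl ethers, and the metal can template medium-ring closure. The C4 oxygen is already present, so the endgame to the enyne would be shorter, which is a point on which it is better. The C9/C10 oxygens are in place, which is equal to the chosen plan.
- Against it here: A6 needs the C6–O–C12 ether with both flanking stereocentres preset, which is the hardest bond of the molecule to make stereoselectively. Only C9 is set, the C7 ketone needs a diastereoselective reduction, and α-alkoxy ketones are themselves cleaved by the reagent, which threatens the ring C6–O bond.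
- Comparison: the mechanism is gentler, but the structural gain per step is smaller (one stereocentre against two), and the precursor would be longer to make than 24.

Key step: step 15

Assumption: the (+)-Ipc2BOMe-derived borane of step 7 is taken to deliver the allyl group to the Re face of C10; should the sense be the reverse, the (−)-antipode is used and nothing else changes.

## Steps

Step 1
Reactants: 1 2-deoxy-L-ribose
Product: 2 (2S,3R)-hex-5-ene-1,2,3-triol
Conditions: Ph3PCH3Br, KOtBu, THF, 0 °C → reflux
Reagents that add atoms: methyltriphenylphosphonium bromide, C[P+](c1ccccc1)(c1ccccc1)c1ccccc1.[Br-]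
Why: Wittig methylenation of the hydroxy-aldehyde form of the lactol, with excess ylide to allow for the free hydroxyls; the new terminal olefin is a latent C10 aldehyde, and C12 and C13 are taken unchanged from the sugar.

Step 2
Reactants: 2 (2S,3R)-hex-5-ene-1,2,3-triol
Product: 4 (1R)-1-[(2S)-oxiran-2-yl]but-3-en-1-ol, via primary tosylate 3 (not isolated)
Conditions: TsCl, Et3N, Bu2SnO (cat.), CH2Cl2, 0 °C; then K2CO3, MeOH, 0 °C
Reagents that add atoms: none
Why: Stannylene-catalysed sulfonylation selects the primary hydroxyl of the terminal 1,2-diol, and carbonate then closes the epoxide by 3-exo-tet attack of O13 on C14, so C13 keeps its configuration; O12 is left as the only free hydroxyl.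

Step 3
Reactants: 4 (1R)-1-[(2S)-oxiran-2-yl]but-3-en-1-ol
Product: 5 (2S)-2-[(1R)-1-(benzyloxy)but-3-en-1-yl]oxirane
Conditions: NaH, BnBr, Bu4NI (cat.), THF, 0 °C → rt
Reagents that add atoms: benzyl bromide, BrCc1ccccc1
Why: Williamson etherification; alkylation of the sodium alkoxide by the activated halide at 0 °C should outrun Payne rearrangement, and the benzyl group marks O12 as the oxygen to be freed later.

Step 4
Reactants: 5 (2S)-2-[(1R)-1-(benzyloxy)but-3-en-1-yl]oxirane; 6 methyllithium
Product: 7 (3S,4R)-4-(benzyloxy)hept-6-en-3-ol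
Conditions: CuI (0.5 equiv per MeLi), Et2O, −40 → 0 °C; H2O
Reagents that add atoms: none
Why: The lithium dimethylcuprate formed in the flask opens the terminal epoxide by SN2 attack at the unsubstituted carbon C14, adding C15 and releasing O13 without touching C13.

Step 5
Reactants: 7 (3S,4R)-4-(benzyloxy)hept-6-en-3-ol
Product: 8 {[(3S,4R)-4-(benzyloxy)hept-6-en-3-yl]oxy}(tert-butyl)dimethylsilane
Conditions: TBSOTf, 2,6-lutidine, CH2Cl2, −78 → 0 °C
Reagents that add atoms: tert-butyldimethylsilyl triflate, CC(C)(C)[Si](C)(C)OS(=O)(=O)C(F)(F)F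
Why: Silylation of a hindered secondary alcohol with the silyl triflate; the O13 silyl ether survives organolithiums, hydrogenolysis and mild acid and is removed only at the end.

Step 6
Reactants: 8 {[(3S,4R)-4-(benzyloxy)hept-6-en-3-yl]oxy}(tert-butyl)dimethylsilane
Product: 10 (3R,4S)-3-(benzyloxy)-4-(tert-butyldimethylsilyloxy)hexanal, via ozonide 9 (not isolated)
Conditions: O3, CH2Cl2, −78 °C; then PPh3, −78 °C → rt
Reagents that add atoms: ozone, [O-][O+]=O
Why: Ozonolysis of the terminal olefin with reductive work-up unmasks the C10 aldehyde under neutral conditions, which avoids β-elimination of the benzyloxy group.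

Step 7
Reactants: 10 (3R,4S)-3-(benzyloxy)-4-(tert-butyldimethylsilyloxy)hexanal; 11 allyl(diisopropylamino)dimethylsilane
Product: 13 (3R,4S,6R,7S)-6-(benzyloxy)-7-(tert-butyldimethylsilyloxy)non-1-ene-3,4-diol, via β-silyl alcohol 12 (not isolated)
Conditions: 11, n-BuLi, TMEDA, Et2O, 0 °C; (+)-Ipc2BOMe, −78 °C; BF3·OEt2; 10, −78 °C; then KF, KHCO3, 30% H2O2, THF/MeOH, rt
Reagents that add atoms: hydrogen peroxide, OO
Why: Allylboration of 10 by the (E)-γ-silylallyl diisopinocampheylborane through a chair transition state gives the anti β-silyl alcohol 12, with the Ipc ligands directing attack to the Re face of C10 (reagent control over the remote C12 ether). Tamao oxidation then replaces silicon by hydroxyl with retention, so C9 and C10 emerge as the anti diol.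

Step 8
Reactants: 13 (3R,4S,6R,7S)-6-(benzyloxy)-7-(tert-butyldimethylsilyloxy)non-1-ene-3,4-diol
Product: 14 (4R,5S)-5-[(2R,3S)-2-(benzyloxy)-3-(tert-butyldimethylsilyloxy)pentyl]-4-ethenyl-2,2-dimethyl-1,3-dioxolane
Conditions: Me2C(OMe)2, PPTS (cat.), CH2Cl2, rt
Reagents that add atoms: 2,2-dimethoxypropane, COC(C)(C)OC
Why: Acid-catalysed transketalisation of the 1,2-diol; the anti diol gives the cis-disubstituted dioxolane that later folds the chain for ring closure.

Step 9
Reactants: 14 (4R,5S)-5-[(2R,3S)-2-(benzyloxy)-3-(tert-butyldimethylsilyloxy)pentyl]-4-ethenyl-2,2-dimethyl-1,3-dioxolane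
Product: 16 2-[(4R,5S)-5-[(2R,3S)-2-(benzyloxy)-3-(tert-butyldimethylsilyloxy)pentyl]-2,2-dimethyl-1,3-dioxolan-4-yl]ethan-1-ol, via alkylborane 15 (not isolated)
Conditions: 9-BBN, THF, 0 °C → rt; then NaOH, H2O2, 0 °C
Reagents that add atoms: hydrogen peroxide, OO
Why: Anti-Markovnikov hydroboration–oxidation of the only olefin places the oxygen on C7; it is done before any allyl ether is present, so no second olefin competes.

Step 10
Reactants: 16 2-[(4R,5S)-5-[(2R,3S)-2-(benzyloxy)-3-(tert-butyldimethylsilyloxy)pentyl]-2,2-dimethyl-1,3-dioxolan-4-yl]ethan-1-ol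
Product: 17 2-[(4R,5S)-5-[(2R,3S)-2-(benzyloxy)-3-(tert-butyldimethylsilyloxy)pentyl]-2,2-dimethyl-1,3-dioxolan-4-yl]ethyl acetate
Conditions: Ac2O, pyridine, DMAP (cat.), CH2Cl2, rt
Reagents that add atoms: acetic anhydride, CC(=O)OC(C)=O
Why: Acetylation masks the primary C7 hydroxyl so that O12 is the only hydroxyl present when the allyl group is introduced.

Step 11
Reactants: 17 2-[(4R,5S)-5-[(2R,3S)-2-(benzyloxy)-3-(tert-butyldimethylsilyloxy)pentyl]-2,2-dimethyl-1,3-dioxolan-4-yl]ethyl acetate
Product: 18 2-[(4R,5S)-5-[(2R,3S)-3-(tert-butyldimethylsilyloxy)-2-hydroxypentyl]-2,2-dimethyl-1,3-dioxolan-4-yl]ethyl acetate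
Conditions: H2 (1 atm), Pd(OH)2/C, EtOAc, rt
Reagents that add atoms: none
Why: Hydrogenolysis of the benzyl ether; the molecule holds no olefin at this stage, and the acetate, silyl ether and acetonide are inert in ethyl acetate.

Step 12
Reactants: 18 2-[(4R,5S)-5-[(2R,3S)-3-(tert-butyldimethylsilyloxy)-2-hydroxypentyl]-2,2-dimethyl-1,3-dioxolan-4-yl]ethyl acetate; 19 allyl 2,2,2-trichloroacetimidate
Product: 20 2-[(4R,5S)-5-[(2R,3S)-2-(allyloxy)-3-(tert-butyldimethylsilyloxy)pentyl]-2,2-dimethyl-1,3-dioxolan-4-yl]ethyl acetate
Conditions: TfOH (cat.), CH2Cl2/cyclohexane, 0 °C → rt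
Reagents that add atoms: none
Why: Acid-catalysed alkylation of the alcohol by the protonated imidate; no alkoxide is formed, so the neighbouring O13 silyl group cannot migrate to O12 as it could under Williamson conditions.

Step 13
Reactants: 20 2-[(4R,5S)-5-[(2R,3S)-2-(allyloxy)-3-(tert-butyldimethylsilyloxy)pentyl]-2,2-dimethyl-1,3-dioxolan-4-yl]ethyl acetate
Product: 21 2-[(4R,5S)-5-[(2R,3S)-2-(allyloxy)-3-(tert-butyldimethylsilyloxy)pentyl]-2,2-dimethyl-1,3-dioxolan-4-yl]ethan-1-ol
Conditions: K2CO3, MeOH, 0 °C → rt
Reagents that add atoms: none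
Why: Base-catalysed methanolysis of the primary acetate; no free hydroxyl is vicinal to the silyl ether, so silyl migration is not possible.

Step 14
Reactants: 21 2-[(4R,5S)-5-[(2R,3S)-2-(allyloxy)-3-(tert-butyldimethylsilyloxy)pentyl]-2,2-dimethyl-1,3-dioxolan-4-yl]ethan-1-ol; 22 2-isopropoxy-4,4,5,5-tetramethyl-1,3,2-dioxaborolane
Product: 24 2-[(4R,5S)-5-[(2R,3S)-3-(tert-butyldimethylsilyloxy)-2-{[(1Z)-3-(4,4,5,5-tetramethyl-1,3,2-dioxaborolan-2-yl)prop-1-en-1-yl]oxy}pentyl]-2,2-dimethyl-1,3-dioxolan-4-yl]ethan-1-ol, via dilithio species 23 (not isolated)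
Conditions: sec-BuLi (2.3 equiv), THF, −78 °C; 22, −78 → 0 °C; pH 7 buffer
Reagents that add atoms: none
Why: Metalation–borylation of an allyl ether: the first equivalent of base forms the C7 alkoxide and the second removes an allylic proton α to O12. The oxygen-chelated (Z)-1-alkoxyallyllithium is borylated at its γ-terminus by 22, which fixes the Z enol ether. Carrying C7 as the alkoxide means no protecting group has to be removed later beside the C–B bond.

Step 15
Reactants: 24 2-[(4R,5S)-5-[(2R,3S)-3-(tert-butyldimethylsilyloxy)-2-{[(1Z)-3-(4,4,5,5-tetramethyl-1,3,2-dioxaborolan-2-yl)prop-1-en-1-yl]oxy}pentyl]-2,2-dimethyl-1,3-dioxolan-4-yl]ethan-1-ol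
Product: 26 oxocane alcohol (C4–C15; ring oxygen between C6 and C12; 6R-ethenyl, 7R-hydroxyl, cis-9R,10S-acetonide, 12R-[(1S)-1-(tert-butyldimethylsilyloxy)propyl]), via aldehyde 25 (not isolated)
Conditions: Dess–Martin periodinane, NaHCO3, CH2Cl2, 0 °C → rt; then toluene (0.01 M), 50 °C; aq. NaHCO3
Reagents that add atoms: none
Why: Dess–Martin oxidation under bicarbonate buffer converts the C7 carbinol into aldehyde 25 without acid, fluoride or a base strong enough to touch the enol ether, the C–B bond or the β-oxygen at C9. The carbonyl oxygen of 25 then binds the boron of the tethered pinacol boronate, and the γ-carbon C6 of the (Z)-enol ether attacks C7 through a closed six-membered chair transition state (B, C4, C5, C6, C7, O) with allylic transposition, leaving C4=C5 as a vinyl group and a C7 borate that is hydrolysed on work-up; the closest known reaction type is the intramolecular allylboration of aldehydes by γ-alkoxyallylboronates that closes six- to eight-membered cyclic ethers. The oxocane closes in the 8-exo-trig mode: the tether O12–C12–C11–C10–C9–C8 spans the two carbons of the forming C6–C7 bond, and both π-bonds stay outside the new ring. The C6/C7 relationship is controlled by the Z geometry of the enol ether: O12 sits axial and C8 equatorial on the chair, the only arrangement the short tether allows, and this gives the syn pair, that is vinyl and hydroxyl cis on the ring. The configuration at C6 relative to C12 is controlled by allylic strain about the C12–O12 bond: C12–H lies in the plane of the enol ether and the C11 tether and the C13 side chain lie on opposite faces, so the aldehyde can reach only the face that carries C11, which puts the C13 chain pseudo-equatorial and gives the cis-2,8 (6R) ring. The step needs ring closure to beat oligomerisation and needs the Z geometry to survive; the cis-fused 9,10-acetonide holds C8 and C11 on the same face of a five-membered ring and so folds the chain, high dilution suppresses bimolecular allylboration, and the neutral oxidation keeps the enol ether intact.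

Step 16
Reactants: 26 oxocane alcohol
Product: 27 oxocane bis-silyl ether (as 26, with C7 tert-butyldimethylsilyl ether)
Conditions: TBSOTf, 2,6-lutidine, CH2Cl2, −78 → 0 °C
Reagents that add atoms: tert-butyldimethylsilyl triflate, CC(C)(C)[Si](C)(C)OS(=O)(=O)C(F)(F)F
Why: Silylation of the hindered ring carbinol with the silyl triflate; the C7 oxygen must be masked against the borane, the oxidant and the organolithium of the next three steps.

Step 17
Reactants: 27 oxocane bis-silyl ether
Product: 29 primary alcohol (as 27, with C6 bearing CH2CH2OH in place of ethenyl), via alkylborane 28 (not isolated)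
Conditions: 9-BBN, THF, rt; then NaOH, H2O2, 0 °C
Reagents that add atoms: hydrogen peroxide, OO
Why: Anti-Markovnikov hydroboration–oxidation of the vinyl group places the oxygen on C4; the bulky borane keeps the addition terminal next to the substituted ring carbon.

Step 18
Reactants: 29 primary alcohol
Product: 30 aldehyde (as 27, with C6 bearing CH2CHO)
Conditions: Dess–Martin periodinane, NaHCO3, CH2Cl2, 0 °C → rt
Reagents that add atoms: none
Why: Buffered Dess–Martin oxidation gives the β-alkoxy aldehyde without base, so retro-oxa-Michael opening of the ring is avoided.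

Step 19
Reactants: 30 aldehyde; 31 1,3-bis(triisopropylsilyl)propyne
Product: 32 (Z)-silyl enyne (as 27, with C6 bearing (2Z)-5-(triisopropylsilyl)pent-2-en-4-yn-1-yl)
Conditions: 31, n-BuLi, THF, −78 °C; then 30, −78 °C → rt
Reagents that add atoms: none
Why: Peterson olefination: the lithiated propargylsilane adds to the aldehyde and the β-silyl alkoxide undergoes syn elimination of silanolate. The two bulky triisopropylsilyl groups bias the adduct toward the diastereomer that gives the Z olefin.

Step 20
Reactants: 32 (Z)-silyl enyne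
Product: 33 (3Z,6R,7R,9R,10S,12R,13S)-6,12-epoxy-9,10-(isopropylidenedioxy)pentadec-3-en-1-yne-7,13-diol
Conditions: TBAF, THF, 0 → 40 °C
Reagents that add atoms: none
Why: Fluoride cleaves both tert-butyldimethylsilyl ethers and the alkynyl C–Si bond in one operation; the acetonide and the enyne are inert to fluoride.

Step 21
Reactants: 33 (3Z,6R,7R,9R,10S,12R,13S)-6,12-epoxy-9,10-(isopropylidenedioxy)pentadec-3-en-1-yne-7,13-diol
Product: 34 (3Z,6R,7R,9R,10S,12R,13S)-6,12-epoxy-9,10-(isopropylidenedioxy)pentadec-3-en-1-yne-7,13-diyl diacetate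
Conditions: Ac2O, pyridine, DMAP (cat.), CH2Cl2, rt
Reagents that add atoms: acetic anhydride, CC(=O)OC(C)=O
Why: DMAP-catalysed acetylation of the two secondary hydroxyls while O9 and O10 are still tied in the acetonide, so the acetates can only go to C7 and C13.

Step 22
Reactants: 34 (3Z,6R,7R,9R,10S,12R,13S)-6,12-epoxy-9,10-(isopropylidenedioxy)pentadec-3-en-1-yne-7,13-diyl diacetate
Product: 35 (3Z,6R,7R,9R,10S,12R,13S)-6,12-epoxy-9,10-dihydroxypentadec-3-en-1-yne-7,13-diyl diacetate (target)
Conditions: AcOH/H2O (4:1), 40 °C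
Reagents that add atoms: none
Why: Acid-catalysed hydrolysis of the isopropylidene ketal; aqueous acetic acid leaves the acetates and the enyne untouched, and acyl migration is slow under acidic conditions.

## Compound list

1 | 2-deoxy-L-ribose | O=CC[C@@H](O)[C@@H](O)CO | starting material
2 | (2S,3R)-hex-5-ene-1,2,3-triol | C=CC[C@@H](O)[C@@H](O)CO | intermediate
3 | (2S,3R)-2,3-dihydroxyhex-5-en-1-yl 4-methylbenzenesulfonate | C=CC[C@@H](O)[C@@H](O)COS(=O)(=O)c1ccc(C)cc1 | intermediate
4 | (1R)-1-[(2S)-oxiran-2-yl]but-3-en-1-ol | C=CC[C@@H](O)[C@@H]1CO1 | intermediate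
5 | (2S)-2-[(1R)-1-(benzyloxy)but-3-en-1-yl]oxirane | C=CC[C@@H](OCc1ccccc1)[C@@H]2CO2 | intermediate
6 | methyllithium | [Li]C | starting material
7 | (3S,4R)-4-(benzyloxy)hept-6-en-3-ol | C=CC[C@@H](OCc1ccccc1)[C@@H](O)CC | intermediate
8 | {[(3S,4R)-4-(benzyloxy)hept-6-en-3-yl]oxy}(tert-butyl)dimethylsilane | C=CC[C@@H](OCc1ccccc1)[C@@H](O[Si](C)(C)C(C)(C)C)CC | intermediate
9 | 3-[(2R,3S)-2-(benzyloxy)-3-(tert-butyldimethylsilyloxy)pentyl]-1,2,4-trioxolane (ozonide; ring carbon unassigned) | C1OC(C[C@@H](OCc2ccccc2)[C@@H](O[Si](C)(C)C(C)(C)C)CC)OO1 | intermediate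
10 | (3R,4S)-3-(benzyloxy)-4-(tert-butyldimethylsilyloxy)hexanal | O=CC[C@@H](OCc1ccccc1)[C@@H](O[Si](C)(C)C(C)(C)C)CC | intermediate
11 | allyl(diisopropylamino)dimethylsilane | C=CC[Si](C)(C)N(C(C)C)C(C)C | starting material
12 | (3R,4S,6R,7S)-6-(benzyloxy)-7-(tert-butyldimethylsilyloxy)-3-[(diisopropylamino)dimethylsilyl]non-1-en-4-ol (held in the flask as its diisopinocampheylborinate) | C=C[C@@H]([Si](C)(C)N(C(C)C)C(C)C)[C@@H](O)C[C@@H](OCc1ccccc1)[C@@H](O[Si](C)(C)C(C)(C)C)CC | intermediate
13 | (3R,4S,6R,7S)-6-(benzyloxy)-7-(tert-butyldimethylsilyloxy)non-1-ene-3,4-diol | C=C[C@@H](O)[C@@H](O)C[C@@H](OCc1ccccc1)[C@@H](O[Si](C)(C)C(C)(C)C)CC | intermediate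
14 | (4R,5S)-5-[(2R,3S)-2-(benzyloxy)-3-(tert-butyldimethylsilyloxy)pentyl]-4-ethenyl-2,2-dimethyl-1,3-dioxolane | C=C[C@H]1OC(C)(C)O[C@H]1C[C@@H](OCc2ccccc2)[C@@H](O[Si](C)(C)C(C)(C)C)CC | intermediate
15 | 9-{2-[(4R,5S)-5-[(2R,3S)-2-(benzyloxy)-3-(tert-butyldimethylsilyloxy)pentyl]-2,2-dimethyl-1,3-dioxolan-4-yl]ethyl}-9-borabicyclo[3.3.1]nonane | B1(C2CCCC1CCC2)CC[C@H]3OC(C)(C)O[C@H]3C[C@@H](OCc4ccccc4)[C@@H](O[Si](C)(C)C(C)(C)C)CC | intermediate
16 | 2-[(4R,5S)-5-[(2R,3S)-2-(benzyloxy)-3-(tert-butyldimethylsilyloxy)pentyl]-2,2-dimethyl-1,3-dioxolan-4-yl]ethan-1-ol | OCC[C@H]1OC(C)(C)O[C@H]1C[C@@H](OCc2ccccc2)[C@@H](O[Si](C)(C)C(C)(C)C)CC | intermediate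
17 | 2-[(4R,5S)-5-[(2R,3S)-2-(benzyloxy)-3-(tert-butyldimethylsilyloxy)pentyl]-2,2-dimethyl-1,3-dioxolan-4-yl]ethyl acetate | CC(=O)OCC[C@H]1OC(C)(C)O[C@H]1C[C@@H](OCc2ccccc2)[C@@H](O[Si](C)(C)C(C)(C)C)CC | intermediate
18 | 2-[(4R,5S)-5-[(2R,3S)-3-(tert-butyldimethylsilyloxy)-2-hydroxypentyl]-2,2-dimethyl-1,3-dioxolan-4-yl]ethyl acetate | CC(=O)OCC[C@H]1OC(C)(C)O[C@H]1C[C@@H](O)[C@@H](O[Si](C)(C)C(C)(C)C)CC | intermediate
19 | allyl 2,2,2-trichloroacetimidate | C=CCOC(=N)C(Cl)(Cl)Cl | starting material
20 | 2-[(4R,5S)-5-[(2R,3S)-2-(allyloxy)-3-(tert-butyldimethylsilyloxy)pentyl]-2,2-dimethyl-1,3-dioxolan-4-yl]ethyl acetate | CC(=O)OCC[C@H]1OC(C)(C)O[C@H]1C[C@@H](OCC=C)[C@@H](O[Si](C)(C)C(C)(C)C)CC | intermediate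
21 | 2-[(4R,5S)-5-[(2R,3S)-2-(allyloxy)-3-(tert-butyldimethylsilyloxy)pentyl]-2,2-dimethyl-1,3-dioxolan-4-yl]ethan-1-ol | OCC[C@H]1OC(C)(C)O[C@H]1C[C@@H](OCC=C)[C@@H](O[Si](C)(C)C(C)(C)C)CC | intermediate
22 | 2-isopropoxy-4,4,5,5-tetramethyl-1,3,2-dioxaborolane | CC(C)OB1OC(C)(C)C(C)(C)O1 | starting material
23 | dilithio species of 21 (C7 lithium alkoxide; 1-alkoxyallyl anion on O12) | [Li+].[Li+].[O-]CC[C@H]1OC(C)(C)O[C@H]1C[C@@H](O[CH-]C=C)[C@@H](O[Si](C)(C)C(C)(C)C)CC | intermediate
24 | 2-[(4R,5S)-5-[(2R,3S)-3-(tert-butyldimethylsilyloxy)-2-{[(1Z)-3-(4,4,5,5-tetramethyl-1,3,2-dioxaborolan-2-yl)prop-1-en-1-yl]oxy}pentyl]-2,2-dimethyl-1,3-dioxolan-4-yl]ethan-1-ol | OCC[C@H]1OC(C)(C)O[C@H]1C[C@@H](O/C=C\CB2OC(C)(C)C(C)(C)O2)[C@@H](O[Si](C)(C)C(C)(C)C)CC | intermediate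
25 | 2-[(4R,5S)-5-[(2R,3S)-3-(tert-butyldimethylsilyloxy)-2-{[(1Z)-3-(4,4,5,5-tetramethyl-1,3,2-dioxaborolan-2-yl)prop-1-en-1-yl]oxy}pentyl]-2,2-dimethyl-1,3-dioxolan-4-yl]acetaldehyde | O=CC[C@H]1OC(C)(C)O[C@H]1C[C@@H](O/C=C\CB2OC(C)(C)C(C)(C)O2)[C@@H](O[Si](C)(C)C(C)(C)C)CC | intermediate
26 | oxocane alcohol (6R-ethenyl, 7R-hydroxyl, cis-9R,10S-acetonide, 12R-[(1S)-1-(tert-butyldimethylsilyloxy)propyl]; ring oxygen between C6 and C12) | C=C[C@H]1O[C@@H]([C@H](CC)O[Si](C)(C)C(C)(C)C)C[C@@H]2OC(C)(C)O[C@@H]2C[C@H]1O | intermediate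
27 | oxocane bis-silyl ether (26 with C7 tert-butyldimethylsilyl ether) | C=C[C@H]1O[C@@H]([C@H](CC)O[Si](C)(C)C(C)(C)C)C[C@@H]2OC(C)(C)O[C@@H]2C[C@H]1O[Si](C)(C)C(C)(C)C | intermediate
28 | B-alkyl-9-borabicyclo[3.3.1]nonane from 27 (boron on C4) | B1(C2CCCC1CCC2)CC[C@H]3O[C@@H]([C@H](CC)O[Si](C)(C)C(C)(C)C)C[C@@H]4OC(C)(C)O[C@@H]4C[C@H]3O[Si](C)(C)C(C)(C)C | intermediate
29 | primary alcohol (27 with C6 bearing 2-hydroxyethyl) | OCC[C@H]1O[C@@H]([C@H](CC)O[Si](C)(C)C(C)(C)C)C[C@@H]2OC(C)(C)O[C@@H]2C[C@H]1O[Si](C)(C)C(C)(C)C | intermediate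
30 | aldehyde (27 with C6 bearing 2-oxoethyl) | O=CC[C@H]1O[C@@H]([C@H](CC)O[Si](C)(C)C(C)(C)C)C[C@@H]2OC(C)(C)O[C@@H]2C[C@H]1O[Si](C)(C)C(C)(C)C | intermediate
31 | 1,3-bis(triisopropylsilyl)propyne | CC(C)[Si](C(C)C)(C(C)C)CC#C[Si](C(C)C)(C(C)C)C(C)C | starting material
32 | (Z)-silyl enyne (27 with C6 bearing (2Z)-5-(triisopropylsilyl)pent-2-en-4-yn-1-yl) | CC(C)[Si](C(C)C)(C(C)C)C#C/C=C\C[C@H]1O[C@@H]([C@H](CC)O[Si](C)(C)C(C)(C)C)C[C@@H]2OC(C)(C)O[C@@H]2C[C@H]1O[Si](C)(C)C(C)(C)C | intermediate
33 | (3Z,6R,7R,9R,10S,12R,13S)-6,12-epoxy-9,10-(isopropylidenedioxy)pentadec-3-en-1-yne-7,13-diol | C#C/C=C\C[C@H]1O[C@@H]([C@H](CC)O)C[C@@H]2OC(C)(C)O[C@@H]2C[C@H]1O | intermediate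
34 | (3Z,6R,7R,9R,10S,12R,13S)-6,12-epoxy-9,10-(isopropylidenedioxy)pentadec-3-en-1-yne-7,13-diyl diacetate | C#C/C=C\C[C@H]1O[C@@H]([C@H](CC)OC(C)=O)C[C@@H]2OC(C)(C)O[C@@H]2C[C@H]1OC(C)=O | intermediate
35 | (3Z,6R,7R,9R,10S,12R,13S)-6,12-epoxy-9,10-dihydroxypentadec-3-en-1-yne-7,13-diyl diacetate | C#C/C=C\C[C@H]1O[C@@H]([C@H](CC)OC(C)=O)C[C@H](O)[C@H](O)C[C@H]1OC(C)=O | target

## Step count and least certain steps

Total: 22 steps. Longest linear sequence: 22 steps (1 → 35). The other building blocks (6, 11, 19, 22, 31) are commercial and enter directly.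

**Step 15 (key step).** Three things are most likely to go wrong:
- protonation of the enol ether or loss of the C–B bond during the oxidation;
- bimolecular allylboration (oligomerisation) outpacing the eight-membered closure, since pinacol allylboronates are slow;
- incomplete rotamer control about C12–O12, which would erode the cis-2,8 selectivity.

The fallback replaces boron by tin so that oxidation and cyclisation are separated. It sets out from 21: double deprotonation with sec-BuLi as in step 14 and quenching with Bu3SnCl should give the (Z)-γ-alkoxyallyl stannane carrying the free C7 hydroxyl, hydroxy stannane F1. Buffered Dess–Martin oxidation should give aldehyde stannane F2, which does not react with its own aldehyde at room temperature and can be purified. Heating F2 in dilute toluene (110 °C) should close the ring through the same kind of cyclic six-membered transition state, and hydrolysis of the tin alkoxide returns to the route at 26.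

**Step 7.** The risks are incomplete facial control if the reagent and the β-benzyloxy centre are mismatched, and loss of material through Peterson-type elimination of the β-hydroxysilane under the fluoride/peroxide conditions. The fallback sets out from 10 and uses an iridium-catalysed transfer-hydrogenative anti-(α-acyloxy)allylation. With prop-2-ene-1,1-diyl dibenzoate, a cyclometalated π-allyliridium catalyst formed from [Ir(cod)Cl]2, a SEGPHOS ligand and a nitrobenzoic acid, and isopropanol as reductant, it should give the anti mono-benzoate F3. Methanolysis (K2CO3, MeOH) returns to the route at 13.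

**Step 14.** The risks are sluggish or unselective metalation of the allyl ether in the presence of the lithium alkoxide aggregate, and Wittig rearrangement if the anion warms before it is trapped. The fallback sets out from 21: silylation (TMSCl, Et3N) gives the trimethylsilyl ether F4. Monometalation with sec-BuLi and trapping with 22 gives the silylated boronate F5. Brief K2CO3/MeOH at 0 °C removes the trimethylsilyl group and returns to the route at 24.

**Step 12.** The risks are acid-promoted migration of the acetonide toward O12 (a syn-1,3-dioxane is accessible) and desilylation before the hindered hydroxyl is alkylated. The fallback sets out from 18: a neutral Tsuji–Trost O-allylation with allyl ethyl carbonate, Pd2(dba)3 and dppb in THF at 65 °C passes through a π-allyl palladium species and no strong acid. It returns to the route at 20 and makes no new compound (F0).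

**Step 19.** The risks are enolisation or β-elimination (ring opening) of the β-alkoxy aldehyde by the basic propargyl lithium, and incomplete Z-selectivity. The fallback sets out from 30: Stork–Zhao olefination (Ph3PCH2I iodide, NaN(SiMe3)2, THF/DMPU, −78 °C) should give the (Z)-vinyl iodide F6. Sonogashira coupling with (triisopropylsilyl)acetylene (Pd(PPh3)4, zerovalent palladium; CuI; iPr2NH) returns to the route at 32.

## Further compounds

F1 | step 15 | 2-[(4R,5S)-5-[(2R,3S)-3-(tert-butyldimethylsilyloxy)-2-{[(1Z)-3-(tributylstannyl)prop-1-en-1-yl]oxy}pentyl]-2,2-dimethyl-1,3-dioxolan-4-yl]ethan-1-ol | OCC[C@H]1OC(C)(C)O[C@H]1C[C@@H](O/C=C\C[Sn](CCCC)(CCCC)CCCC)[C@@H](O[Si](C)(C)C(C)(C)C)CC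
F2 | step 15 | 2-[(4R,5S)-5-[(2R,3S)-3-(tert-butyldimethylsilyloxy)-2-{[(1Z)-3-(tributylstannyl)prop-1-en-1-yl]oxy}pentyl]-2,2-dimethyl-1,3-dioxolan-4-yl]acetaldehyde | O=CC[C@H]1OC(C)(C)O[C@H]1C[C@@H](O/C=C\C[Sn](CCCC)(CCCC)CCCC)[C@@H](O[Si](C)(C)C(C)(C)C)CC
F3 | step 7 | (3R,4S,6R,7S)-6-(benzyloxy)-7-(tert-butyldimethylsilyloxy)-4-hydroxynon-1-en-3-yl benzoate | C=C[C@@H](OC(=O)c1ccccc1)[C@@H](O)C[C@@H](OCc2ccccc2)[C@@H](O[Si](C)(C)C(C)(C)C)CC
F4 | step 14 | trimethylsilyl ether of 21 | C[Si](C)(C)OCC[C@H]1OC(C)(C)O[C@H]1C[C@@H](OCC=C)[C@@H](O[Si](C)(C)C(C)(C)C)CC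
F5 | step 14 | trimethylsilyl ether of 24 | C[Si](C)(C)OCC[C@H]1OC(C)(C)O[C@H]1C[C@@H](O/C=C\CB2OC(C)(C)C(C)(C)O2)[C@@H](O[Si](C)(C)C(C)(C)C)CC
F6 | step 19 | (Z)-vinyl iodide (27 with C6 bearing (2Z)-3-iodoprop-2-en-1-yl) | I/C=C\C[C@H]1O[C@@H]([C@H](CC)O[Si](C)(C)C(C)(C)C)C[C@@H]2OC(C)(C)O[C@@H]2C[C@H]1O[Si](C)(C)C(C)(C)C
F0 | step 12 | none | none
A1 | alternative 1 | cis-2,8-disubstituted oxocene (C9=C10 ring olefin, C7 silyl ether, C13 benzyl ether, C4 pivalate) | CC(C)(C)C(=O)OCC[C@H]1O[C@@H]([C@H](CC)OCc2ccccc2)C/C=C\C[C@H]1O[Si](C)(C)C(C)(C)C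
A2 | alternative 1 | α-acetoxy ether precursor (C12 acetal carbon unassigned; terminal C10=C11 olefin) | CC(C)(C)C(=O)OCC[C@@H](OC(OC(C)=O)[C@H](CC)OCc1ccccc1)[C@@H](CCC=C)O[Si](C)(C)C(C)(C)C
A3 | alternative 2 | (8R,Z)-8-[(1S)-1-(tert-butyldimethylsilyloxy)propyl]-3,4,7,8-tetrahydro-2H-oxocin-2-one | O=C1O[C@@H]([C@H](CC)O[Si](C)(C)C(C)(C)C)C/C=C\CC1
A4 | alternative 2 | ketene acetal, (6R)-6-[(1S)-1-(tert-butyldimethylsilyloxy)propyl]-4-ethenyl-2-methylidene-1,3-dioxane (C4 unassigned) | C=CC1C[C@H]([C@H](CC)O[Si](C)(C)C(C)(C)C)OC(=C)O1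
A5 | alternative 3 | oxocan-3-one with C7 ketone, free C9 hydroxyl, C10 and C13 silyl ethers, C4 p-methoxybenzyl ether | COc1ccc(COCC[C@H]2O[C@@H]([C@H](CC)O[Si](C)(C)C(C)(C)C)C[C@H](O[Si](C)(C)C(C)(C)C)[C@H](O)CC2=O)cc1
A6 | alternative 3 | bromomethyl ketone aldehyde precursor (C7 ketone, C8 bromide, C9 aldehyde) | COc1ccc(COCC[C@@H](O[C@@H]([C@H](CC)O[Si](C)(C)C(C)(C)C)C[C@H](O[Si](C)(C)C(C)(C)C)C=O)C(=O)CBr)cc1
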